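**Plan**

Labels: the seven-membered ring consists of Ca (CH on the styryl phenol ring C), Cb (CH bearing 4-hydroxyphenyl ring E), two carbons of resorcinol ring F, Cc (CH shared with the dihydrofuran) and two carbons of ring D. Cd is the O-CH(ring G) of the dihydrofuran fused to ring D.
Cuts, in retrosynthetic order: ring C–vinyl carbon (Heck), Cb–ring F (Friedel–Crafts, traded for an O–Cb bond), Ca–Cb (carbene C–H insertion), Ca–ring D (aryllithium plus aldehyde), Cc–Cd (a first C–H insertion), Cc–ring D (Friedel–Crafts acylation).
Enabling feature: Ca is ortho to the oxygen of ring C, so bonding that oxygen to Cb makes Ca/Cb the C3/C2 of a 2,3-diaryl-2,3-dihydrobenzofuran. This ring is absent from the target; a diaryl carbene at Ca can close it by inserting into the O-CH2 of a 4-methoxybenzyl ether, and acid can later exchange its anisylic O–Cb bond for Cb–ring F.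
Forward order: dihydrofuran on ring D (cis, then trans), temporary dihydrofuran on ring C, seven-membered ring as the temporary ring opens. The benzofuran half comes from the same bromo-dihydrobenzofuran by dehydrogenation and is joined last through the alkene.
Stereochemistry: Cc from Rh2(PTAD)4, Cd by acid equilibration to trans, Ca from Rh2(PTAD)4, Cb by ring closure anti to ring C, E-alkene from the Heck reaction.
Protecting groups: methyl ethers serve until both halves are complete and are exchanged for acetates before the coupling, so the stilbene never meets BBr3.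

Key step: step 12

Of the two commercial antipodes of Rh2(PTAD)4, the one that delivers the (2R,3S)-cis-dihydrobenzofuran is meant in step 5, and the one that delivers the (2S,3R)-cis ring in step 12.

**Route**

Step 1
Reactants: 1 1-bromo-3,5-dimethoxybenzene; 2 3,5-dimethoxybenzoyl chloride
Product: 3 (2-bromo-4,6-dimethoxyphenyl)(3,5-dimethoxyphenyl)methanone
Conditions: AlCl3 (1.2 equiv), CH2Cl2, 0 °C to rt
Reagents that add atoms: none
Why: Friedel–Crafts acylation should take the carbon next to bromine, which is para to one methoxy group, ortho to the other and less crowded than the site between the two methoxy groups, the preference this arene also shows in Vilsmeier formylation.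

Step 2
Reactants: 3 (2-bromo-4,6-dimethoxyphenyl)(3,5-dimethoxyphenyl)methanone
Product: 4 (2-bromo-6-hydroxy-4-methoxyphenyl)(3,5-dimethoxyphenyl)methanone
Conditions: BCl3 (1.5 equiv), CH2Cl2, −78 °C to 0 °C; H2O
Reagents that add atoms: none
Why: BCl3 binds the carbonyl oxygen and the neighbouring methoxy oxygen in a six-membered chelate and therefore cleaves only that methyl ether (chelation-directed ortho demethylation of aryl ketones).

Step 3
Reactants: 4 (2-bromo-6-hydroxy-4-methoxyphenyl)(3,5-dimethoxyphenyl)methanone; 5 4-methoxybenzyl chloride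
Product: 6 {2-bromo-4-methoxy-6-[(4-methoxybenzyl)oxy]phenyl}(3,5-dimethoxyphenyl)methanone
Conditions: K2CO3, DMF, 60 °C
Reagents that add atoms: none
Why: Williamson etherification of the phenoxide installs the CH2 group that becomes Cd and the anisyl ring that becomes ring G.

Step 4
Reactants: 6 {2-bromo-4-methoxy-6-[(4-methoxybenzyl)oxy]phenyl}(3,5-dimethoxyphenyl)methanone
Product: 7 hydrazone of 6 (C=N isomers, both usable)
Conditions: N2H4·H2O (30 equiv), AcOH (cat.), n-BuOH, 120 °C, sealed tube
Reagents that add atoms: hydrazine, NN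
Why: This is a hydrazone condensation, run with a large excess of hydrazine, acid catalysis and heat because the carbonyl group carries a 2,6-disubstituted ring, conditions that the ether and the electron-rich aryl bromide tolerate.

Step 5
Reactants: 7 hydrazone of 6
Product: 9 (2R,3S)-4-bromo-3-(3,5-dimethoxyphenyl)-6-methoxy-2-(4-methoxyphenyl)-2,3-dihydro-1-benzofuran (cis), via diazo compound 8 (not isolated)
Conditions: MnO2 (10 equiv), CH2Cl2, rt; filtration through Celite; filtrate added slowly to Rh2(PTAD)4 (1 mol %, using the enantiomer that gives 2R,3S), CH2Cl2, 0 °C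
Reagents that add atoms: none
Why: MnO2 dehydrogenates the hydrazone to the diaryldiazomethane, whose dirhodium carbene inserts 1,5 into the O-CH2 group (known enantioselective donor–donor carbene C–H insertion), the catalyst pocket setting Cc as S and the fast collapse placing the two aryl groups cis (Cd R).

Step 6
Reactants: 9 cis-dihydrobenzofuran (2R,3S)
Product: 10 (2S,3S)-4-bromo-3-(3,5-dimethoxyphenyl)-6-methoxy-2-(4-methoxyphenyl)-2,3-dihydro-1-benzofuran (trans)
Conditions: BF3·OEt2 (20 mol %), CH2Cl2 (0.02 M), −20 °C to 0 °C
Reagents that add atoms: none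
Why: The Lewis acid reversibly ionises the O–Cd bond to an anisyl-stabilised cation that the ring D oxygen recaptures, so Cd equilibrates to the more stable trans arrangement (S) while Cc takes no part and keeps its configuration (acid epimerisation of cis-2-aryl-dihydrobenzofurans).

Step 7
Reactants: 11 5-bromosalicylaldehyde; 5 4-methoxybenzyl chloride
Product: 12 5-bromo-2-[(4-methoxybenzyl)oxy]benzaldehyde
Conditions: K2CO3, DMF, 50 °C
Reagents that add atoms: none
Why: Williamson etherification places on the ring C oxygen the CH2 group that becomes Cb and the anisyl ring that becomes ring E.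

Step 8
Reactants: 10 trans-bromide (2S,3S); 12 5-bromo-2-[(4-methoxybenzyl)oxy]benzaldehyde
Product: 14 {5-bromo-2-[(4-methoxybenzyl)oxy]phenyl}[(2S,3S)-3-(3,5-dimethoxyphenyl)-6-methoxy-2-(4-methoxyphenyl)-2,3-dihydro-1-benzofuran-4-yl]methanol (both carbinol epimers), via aryllithium 13 (not isolated)
Conditions: n-BuLi (1.05 equiv), THF, −78 °C, 10 min; then 12, −78 °C; H2O
Reagents that add atoms: none
Why: Bromine–lithium exchange at −78 °C outruns deprotonation at Cc or Cd, and the aryllithium adds to the aldehyde faster than it exchanges with the ring C bromide; the new carbinol centre is removed in step 9.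

Step 9
Reactants: 14 diaryl carbinol
Product: 15 {5-bromo-2-[(4-methoxybenzyl)oxy]phenyl}[(2S,3S)-3-(3,5-dimethoxyphenyl)-6-methoxy-2-(4-methoxyphenyl)-2,3-dihydro-1-benzofuran-4-yl]methanone
Conditions: Dess–Martin periodinane (1.3 equiv), CH2Cl2, rt
Reagents that add atoms: none
Why: Dess–Martin oxidation converts hindered diaryl carbinols to ketones under near-neutral conditions that leave the benzyl ether, the bromide and the dihydrobenzofuran untouched.

Step 10
Reactants: 15 diaryl ketone
Product: 16 hydrazone of 15 (C=N isomers, both usable)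
Conditions: N2H4·H2O (30 equiv), AcOH (cat.), n-BuOH, 110 °C
Reagents that add atoms: hydrazine, NN
Why: This is a hydrazone condensation on a benzophenone with one ortho substituent on each ring, less shielded than 6, and no stereocentre is acidic enough to suffer under these conditions.

Step 11
Reactants: 16 hydrazone of 15
Product: 17 (2S,3S)-4-[{5-bromo-2-[(4-methoxybenzyl)oxy]phenyl}(diazo)methyl]-3-(3,5-dimethoxyphenyl)-6-methoxy-2-(4-methoxyphenyl)-2,3-dihydro-1-benzofuran
Conditions: MnO2 (10 equiv), CH2Cl2, rt; filtration through Celite, concentration in the cold, used at once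
Reagents that add atoms: none
Why: Heterogeneous MnO2 dehydrogenation of diaryl ketone hydrazones is the standard mild entry to diaryldiazomethanes, and filtration removes the oxidant before the catalyst is met.

Step 12
Reactants: 17 diaryldiazomethane
Product: 18 (2S,3R)-5-bromo-3-[(2S,3S)-3-(3,5-dimethoxyphenyl)-6-methoxy-2-(4-methoxyphenyl)-2,3-dihydro-1-benzofuran-4-yl]-2-(4-methoxyphenyl)-2,3-dihydro-1-benzofuran (temporary ring cis; Ca R, Cb S, Cc S, Cd S)
Conditions: Rh2(PTAD)4 (1–2 mol %, using the enantiomer that gives Ca R), CH2Cl2, 0 °C, 17 added over 2 h by syringe pump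
Reagents that add atoms: none
Why: On the dirhodium core 17 loses N2 and gives a donor–donor carbene at Ca, which draws a hydride-like hydrogen from the O-CH2 group of the 4-methoxybenzyl ether and collapses without delay to the Ca–Cb bond. The closest known reaction type is exactly this one, the enantioselective dirhodium-catalysed insertion of diaryl carbenes into benzylic ether C–H bonds to give 2,3-diaryl-2,3-dihydrobenzofurans. The single ring closed is the five-membered O-heterocycle on ring C, by 1,5-insertion (Ca, two carbons of ring C, oxygen, Cb). Ca (R) is controlled by the chiral carboxylate pocket of Rh2(PTAD)4, which fixes the carbene face that receives the hydrogen; as Cc and Cd are already in place, the antipode is dictated by the target and cannot be picked for a matched pairing, so the step counts on catalyst control outweighing the bias of ring F next door. Cb (S, aryl groups cis) follows from collapse of the tight ion pair in the geometry of the hydrogen transfer and does not matter, since step 13 erases it. The selectivity needed is for this CH2 over attack on electron-rich ring F, over Cc–H and Cd–H and over azine formation: the CH2 is the most hydridic C–H and the only one whose insertion gives an unstrained ring (Cc–H would give a four-membered ring, Cd–H a bridged arene), the weakly electrophilic donor–donor carbene is slow to add to arenes, and slow addition keeps the diazo concentration low.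

Step 13
Reactants: 18 bis(dihydrobenzofuran)
Product: 19 4-bromo-2-[(1S,6R,7S,11bS)-4,8,10-trimethoxy-1,7-bis(4-methoxyphenyl)-1,6,7,11b-tetrahydrobenzo[6,7]cyclohepta[1,2,3-cd][1]benzofuran-6-yl]phenol (C1 = Cd, C6 = Ca, C7 = Cb, C11b = Cc)
Conditions: BF3·OEt2 (50 mol %), CH2Cl2 (0.005 M), −78 °C to −20 °C
Reagents that add atoms: none
Why: BF3 ionises the O–Cb bond of the strained cis ring to an anisyl-stabilised cation, and the ring F carbon ortho to Cc, activated ortho/para by its two methoxy groups, captures it irreversibly in a seven-membered intramolecular Friedel–Crafts alkylation (the acid-induced dihydrobenzofuran-to-cycloheptane change known among oligostilbenes) with ring E going anti to ring C so that Cb becomes S, while ionisation of the O–Cd bond is harmless because that cation has no partner but its own oxygen and recloses trans.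

Step 14
Reactants: 19 ring-switched bromophenol
Product: 21 hexaacetate of the ring-switched bromide (Ca R; Cb S; Cc S; Cd S), via hexaphenol 20 (not isolated)
Conditions: BBr3 (15 equiv), CH2Cl2, −78 °C to rt; H2O; then Ac2O, pyridine, DMAP (cat.), rt
Reagents that add atoms: acetic anhydride, CC(=O)OC(C)=O
Why: BBr3 cleaves the five aryl methyl ethers at a stage where no alkene is present and where an opened O–Cd bond can only reclose trans, and acetylation of the crude hexaphenol gives a stable, chromatographable bromide that is also less electron-rich for the Heck reaction.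

Step 15
Reactants: 10 trans-bromide (2S,3S)
Product: 22 4-bromo-3-(3,5-dimethoxyphenyl)-6-methoxy-2-(4-methoxyphenyl)-1-benzofuran
Conditions: DDQ (1.5 equiv), 1,4-dioxane, 90 °C
Reagents that add atoms: none
Why: DDQ abstracts hydride from the oxygen- and anisyl-stabilised C2–H, and loss of the C3 proton aromatises the ring, the known dehydrogenation of 2,3-diaryl-dihydrobenzofurans to benzofurans.

Step 16
Reactants: 22 bromobenzofuran tetramethyl ether
Product: 24 4-bromo-6-acetoxy-2-(4-acetoxyphenyl)-3-(3,5-diacetoxyphenyl)-1-benzofuran, via tetraphenol 23 (not isolated)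
Conditions: BBr3 (10 equiv), CH2Cl2, −78 °C to rt; H2O; then Ac2O, pyridine, DMAP (cat.), rt
Reagents that add atoms: acetic anhydride, CC(=O)OC(C)=O
Why: The fully aromatic benzofuran has no acid-labile bond, so BBr3 demethylation followed by acetylation of the crude phenol is routine.

Step 17
Reactants: 24 bromobenzofuran tetraacetate
Product: 25 6-acetoxy-2-(4-acetoxyphenyl)-3-(3,5-diacetoxyphenyl)-4-vinyl-1-benzofuran
Conditions: tributyl(vinyl)stannane (1.3 equiv), Pd(PPh3)4 (5 mol %), BHT (cat.), toluene, 100 °C
Reagents that add atoms: tributyl(vinyl)stannane, C=C[Sn](CCCC)(CCCC)CCCC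
Why: Stille vinylation runs without base and therefore spares the aryl acetates.

Step 18
Reactants: 21 bromide hexaacetate; 25 vinylbenzofuran tetraacetate
Product: 26 decaacetate of the target (E-alkene; Ca R, Cb S, Cc S, Cd S)
Conditions: Pd(OAc)2 (10 mol %), P(o-tol)3 (25 mol %), Et3N, DMF, 100 °C
Reagents that add atoms: none
Why: In this Mizoroki–Heck reaction the unhindered bromide para to an acetoxy group adds to zerovalent palladium, the aryl group goes to the terminal carbon of the styrene, and syn insertion followed by syn β-hydride elimination gives the E-stilbene, as known for acetoxy-substituted styrenes and aryl halides.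

Step 19
Reactants: 26 decaacetate
Product: 27 target CNP0339094.1
Conditions: NH3 (7 M in MeOH), 0 °C to rt, argon
Reagents that add atoms: none
Why: Ammonolysis removes aryl acetates under mild, acid-free conditions, so the stilbene, the electron-rich resorcinol next to it and the four stereocentres are not exposed to any cation-forming reagent.

**Compound list**

1 | 1-bromo-3,5-dimethoxybenzene | COc1cc(Br)cc(OC)c1 | starting material
2 | 3,5-dimethoxybenzoyl chloride | COc1cc(cc(OC)c1)C(Cl)=O | starting material
3 | (2-bromo-4,6-dimethoxyphenyl)(3,5-dimethoxyphenyl)methanone | COc1cc(Br)c(C(=O)c2cc(OC)cc(OC)c2)c(OC)c1 | intermediate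
4 | (2-bromo-6-hydroxy-4-methoxyphenyl)(3,5-dimethoxyphenyl)methanone | COc1cc(O)c(C(=O)c2cc(OC)cc(OC)c2)c(Br)c1 | intermediate
5 | 4-methoxybenzyl chloride | COc1ccc(CCl)cc1 | starting material
6 | {2-bromo-4-methoxy-6-[(4-methoxybenzyl)oxy]phenyl}(3,5-dimethoxyphenyl)methanone | COc1ccc(COc2cc(OC)cc(Br)c2C(=O)c2cc(OC)cc(OC)c2)cc1 | intermediate
7 | hydrazone of 6 | COc1ccc(COc2cc(OC)cc(Br)c2C(=NN)c2cc(OC)cc(OC)c2)cc1 | intermediate
8 | 1-bromo-2-[diazo(3,5-dimethoxyphenyl)methyl]-5-methoxy-3-[(4-methoxybenzyl)oxy]benzene | COc1ccc(COc2cc(OC)cc(Br)c2C(=[N+]=[N-])c2cc(OC)cc(OC)c2)cc1 | intermediate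
9 | (2R,3S)-4-bromo-3-(3,5-dimethoxyphenyl)-6-methoxy-2-(4-methoxyphenyl)-2,3-dihydro-1-benzofuran (cis) | Brc1cc(OC)cc2c1[C@H](c1cc(OC)cc(OC)c1)[C@H](c1ccc(OC)cc1)O2 | intermediate
10 | (2S,3S)-4-bromo-3-(3,5-dimethoxyphenyl)-6-methoxy-2-(4-methoxyphenyl)-2,3-dihydro-1-benzofuran (trans) | Brc1cc(OC)cc2c1[C@H](c1cc(OC)cc(OC)c1)[C@@H](c1ccc(OC)cc1)O2 | intermediate
11 | 5-bromosalicylaldehyde | O=Cc1cc(Br)ccc1O | starting material
12 | 5-bromo-2-[(4-methoxybenzyl)oxy]benzaldehyde | COc1ccc(COc2ccc(Br)cc2C=O)cc1 | intermediate
13 | (2S,3S)-3-(3,5-dimethoxyphenyl)-6-methoxy-2-(4-methoxyphenyl)-2,3-dihydro-1-benzofuran-4-yllithium | [Li]c1cc(OC)cc2c1[C@H](c1cc(OC)cc(OC)c1)[C@@H](c1ccc(OC)cc1)O2 | intermediate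
14 | diaryl carbinol joining ring C and ring D (both carbinol epimers) | COc1ccc(COc2ccc(Br)cc2C(O)c2cc(OC)cc3c2[C@H](c2cc(OC)cc(OC)c2)[C@@H](c2ccc(OC)cc2)O3)cc1 | intermediate
15 | diaryl ketone joining ring C and ring D | COc1ccc(COc2ccc(Br)cc2C(=O)c2cc(OC)cc3c2[C@H](c2cc(OC)cc(OC)c2)[C@@H](c2ccc(OC)cc2)O3)cc1 | intermediate
16 | hydrazone of 15 | COc1ccc(COc2ccc(Br)cc2C(=NN)c2cc(OC)cc3c2[C@H](c2cc(OC)cc(OC)c2)[C@@H](c2ccc(OC)cc2)O3)cc1 | intermediate
17 | diaryldiazomethane at Ca (precursor of the key step) | COc1ccc(COc2ccc(Br)cc2C(=[N+]=[N-])c2cc(OC)cc3c2[C@H](c2cc(OC)cc(OC)c2)[C@@H](c2ccc(OC)cc2)O3)cc1 | intermediate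
18 | bis(dihydrobenzofuran) with the temporary cis ring on ring C (product of the key step; Ca R, Cb S, Cc S, Cd S) | COc1ccc(cc1)[C@H]1Oc2ccc(Br)cc2[C@H]1c1cc(OC)cc2c1[C@H](c1cc(OC)cc(OC)c1)[C@@H](c1ccc(OC)cc1)O2 | intermediate
19 | ring-switched bromophenol pentamethyl ether (Ca R, Cb S, Cc S, Cd S) | Oc1ccc(Br)cc1[C@H]1c2cc(OC)cc3c2[C@H](c2cc(OC)cc(OC)c2[C@@H]1c1ccc(OC)cc1)[C@@H](c1ccc(OC)cc1)O3 | intermediate
20 | ring-switched bromide hexaphenol | Oc1ccc(Br)cc1[C@H]1c2cc(O)cc3c2[C@H](c2cc(O)cc(O)c2[C@@H]1c1ccc(O)cc1)[C@@H](c1ccc(O)cc1)O3 | intermediate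
21 | ring-switched bromide hexaacetate | CC(=O)Oc1ccc(Br)cc1[C@H]1c2cc(OC(C)=O)cc3c2[C@H](c2cc(OC(C)=O)cc(OC(C)=O)c2[C@@H]1c1ccc(OC(C)=O)cc1)[C@@H](c1ccc(OC(C)=O)cc1)O3 | intermediate
22 | 4-bromo-3-(3,5-dimethoxyphenyl)-6-methoxy-2-(4-methoxyphenyl)-1-benzofuran | COc1ccc(cc1)-c1oc2cc(OC)cc(Br)c2c1-c1cc(OC)cc(OC)c1 | intermediate
23 | 5-[4-bromo-6-hydroxy-2-(4-hydroxyphenyl)-1-benzofuran-3-yl]benzene-1,3-diol | Oc1ccc(cc1)-c1oc2cc(O)cc(Br)c2c1-c1cc(O)cc(O)c1 | intermediate
24 | tetraacetate of 23 | CC(=O)Oc1ccc(cc1)-c1oc2cc(OC(C)=O)cc(Br)c2c1-c1cc(OC(C)=O)cc(OC(C)=O)c1 | intermediate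
25 | 6-acetoxy-2-(4-acetoxyphenyl)-3-(3,5-diacetoxyphenyl)-4-vinyl-1-benzofuran | CC(=O)Oc1ccc(cc1)-c1oc2cc(OC(C)=O)cc(C=C)c2c1-c1cc(OC(C)=O)cc(OC(C)=O)c1 | intermediate
26 | decaacetate of the target | CC(=O)Oc1ccc(-c2oc3cc(OC(C)=O)cc(/C=C/c4ccc(OC(C)=O)c([C@H]5c6cc(OC(C)=O)cc7c6[C@H](c6cc(OC(C)=O)cc(OC(C)=O)c6[C@@H]5c5ccc(OC(C)=O)cc5)[C@@H](c5ccc(OC(C)=O)cc5)O7)c4)c3c2-c2cc(OC(C)=O)cc(OC(C)=O)c2)cc1 | intermediate
27 | CNP0339094.1 (Ca R, Cb S, Cc S, Cd S, E-alkene) | Oc1ccc(-c2oc3cc(O)cc(/C=C/c4ccc(O)c([C@H]5c6cc(O)cc7c6[C@H](c6cc(O)cc(O)c6[C@@H]5c5ccc(O)cc5)[C@@H](c5ccc(O)cc5)O7)c4)c3c2-c2cc(O)cc(O)c2)cc1 | target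

**Step count**

Total step count: 19.
Longest linear sequence: 15 (steps 1–6, 8–14, 18, 19).

**Steps most likely to fail**

Step 12. The carbene may be intercepted by the neighbouring ring F or may dimerise to the azine. Facial selectivity may also be poor, because the catalyst may have to work against the bias of Cc.
The fallback sets out from 15 and comes back at 19; it makes the Ca–Cb bond by polar one-carbon homologation instead of C–H insertion. Ketone 15 is treated with dimethylsulfonium methylide (Me3SI, NaH, DMSO/THF, Corey–Chaykovsky reaction) to give the 1,1-diaryl epoxide F1. ZnI2 in CH2Cl2 rearranges this (Meinwald rearrangement) to the diarylacetaldehyde F2. Its Ca centre is epimerisable, so the two Ca epimers can be separated and the unwanted one re-equilibrated with DBU. 4-Methoxyphenylmagnesium bromide in THF at −78 °C then adds to give the carbinol F3 (Cb as a mixture, which is of no account). BF3·OEt2 in dilute CH2Cl2, with pentamethylbenzene as cation trap, ionises the Cb–OH group, takes off the 4-methoxybenzyl ether and closes the seven-membered ring to 19. Ca then rests on substrate control and separation rather than on a catalyst.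

Step 13. At the cation stage Ca may lose its proton, which would flatten Ca. Alternatively the ring C oxygen may simply return, so that the material rests as the trans ether and the slower carbon–carbon closure is not reached.
The fallback sets out from 18 and comes back at 21; it moves the closure from a catalytic isomerisation to a stoichiometric ether cleavage merged with the deprotection. Compound 18 is treated with BBr3 as in step 14. Boron then cleaves the O–Cb bond for good and holds the ring C oxygen until work-up, so it cannot return. Bromide pairs with Cb, so little free cation is available to lose a proton. As the methyl ethers fall, ring F becomes a more nucleophilic boron resorcinolate. Ring closure and demethylation thus occur in one flask to give 20, and acetylation of the crude product gives 21. This path adds no new compound F0.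

Step 4. Condensation may be slow or incomplete, because both faces of the carbonyl group are shielded by the ortho bromine and the ortho benzyloxy group.
The fallback sets out from 4 and comes back at 7; it reverses the order of etherification and condensation. In hydroxy ketone 4 the internal hydrogen bond activates the carbonyl group and holds ring D in its plane, which takes the ortho substituents out of the line of approach. Hydrazine hydrate in EtOH at reflux should therefore give the hydroxy hydrazone F4. Cs2CO3 and 5 in DMF at rt then alkylate the phenoxide oxygen in preference to the weakly nucleophilic hydrazone nitrogen, giving 7.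

**Further compounds**

F1 | step 12 | 1,1-diaryl epoxide from 15 (both epimers at the quaternary carbon) | COc1ccc(COc2ccc(Br)cc2C2(CO2)c2cc(OC)cc3c2[C@H](c2cc(OC)cc(OC)c2)[C@@H](c2ccc(OC)cc2)O3)cc1
F2 | step 12 | diarylacetaldehyde, Ca R | COc1ccc(COc2ccc(Br)cc2[C@H](C=O)c2cc(OC)cc3c2[C@H](c2cc(OC)cc(OC)c2)[C@@H](c2ccc(OC)cc2)O3)cc1
F3 | step 12 | carbinol at Cb bearing 4-methoxyphenyl, Ca R, both Cb epimers | COc1ccc(COc2ccc(Br)cc2[C@H](C(O)c2ccc(OC)cc2)c2cc(OC)cc3c2[C@H](c2cc(OC)cc(OC)c2)[C@@H](c2ccc(OC)cc2)O3)cc1
F0 | step 13 | none | none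
F4 | step 4 | hydroxy hydrazone, the hydrazone of 4 | COc1cc(O)c(C(=NN)c2cc(OC)cc(OC)c2)c(Br)c1
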